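The route rests on opening the dimethylpyran fused to ring B across its C3''=C4'' double bond and its O1''–C2'' bond. C4'' sits on C3' between O2' and O4', so it is a latent aldehyde carbon of a salicylaldehyde whose phenol is the pyran oxygen. In one operation, a catalytic Petasis condensation of this ring-B salicylaldehyde with 2-methylprop-1-enylboronic acid, amine loss and oxa-6π-electrocyclization build the whole 2,2-dimethyl-2H-chromene. The precursor is the (R)-isoflavan with a 2'-hydroxy-3'-formyl-4'-benzyloxy ring B and a 7-O-methylated ring A. Its stereocenter comes from iridium-catalysed asymmetric hydrogenation of an isoflavene made by Claisen rearrangement, DDQ cyclization and Suzuki coupling.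

Key step: step 7

Remarks on the chemistry:
- Locants: chroman O1, C2, C3, C4, C4a, C5–C8, C8a (ring A); ring B primed; fused dimethylpyran double-primed (O1'', C2'' = CMe2, C3'', C4'').
- The only stereocenter is C3, and the target is 3R (priorities C2 > C1' > C4 > H).
- Assumption: 5-(benzyloxy)-2-bromophenol (8) is bought.
- Assumption: the facial sense of the iridium catalyst in step 5 has to be confirmed on the substrate, and the ligand antipode that gives 3R is used.

Step 1
Reactants: 1 2-hydroxy-4,6-dimethoxybenzaldehyde; 2 2,3-dibromoprop-1-ene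
Product: 3 2-[(2-bromoprop-2-en-1-yl)oxy]-4,6-dimethoxybenzaldehyde
Conditions: K2CO3, DMF, 60 °C
Reagents that add atoms: none
Why: Williamson ether synthesis, in which the phenoxide displaces the allylic bromide of 2 (SN2) while the vinylic bromide stays inert.

Step 2
Reactants: 3 2-[(2-bromoprop-2-en-1-yl)oxy]-4,6-dimethoxybenzaldehyde
Product: 5 3-(2-bromoprop-2-en-1-yl)-2-hydroxy-4,6-dimethoxybenzaldehyde, via Claisen dienone 4 (not isolated)
Conditions: 1,2-dichlorobenzene, 180 °C, sealed tube
Reagents that add atoms: none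
Why: Aromatic Claisen rearrangement, in which the [3,3] shift can only go to C3, the one free ortho position (the other carries the formyl group), so the three-carbon unit should end up between the liberated phenol and the 4-methoxy group.

Step 3
Reactants: 5 3-(2-bromoprop-2-en-1-yl)-2-hydroxy-4,6-dimethoxybenzaldehyde
Product: 7 3-bromo-5,7-dimethoxy-2H-chromene-8-carbaldehyde, via ortho-quinone methide 6 (not isolated)
Conditions: DDQ (1.05 equiv), 1,4-dioxane, 80 °C
Reagents that add atoms: none
Why: DDQ dehydrogenative cyclization of an ortho-allylphenol, in which hydride abstraction from the benzylic CH2 (cation stabilized by ortho-OH, ortho-OMe and para-OMe) gives an ortho-quinone methide that closes by oxa-6π-electrocyclization, leaving bromine on C3.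

Step 4
Reactants: 7 3-bromo-5,7-dimethoxy-2H-chromene-8-carbaldehyde; 8 5-(benzyloxy)-2-bromophenol
Product: 10 3-[4-(benzyloxy)-2-hydroxyphenyl]-5,7-dimethoxy-2H-chromene-8-carbaldehyde, via vinylboronate 9 (not isolated)
Conditions: B2pin2, Pd(dppf)Cl2 (5 mol%), KOAc, 1,4-dioxane, 80 °C; then 8, aq. K3PO4, 90 °C
Reagents that add atoms: none
Why: Miyaura borylation of the vinyl bromide followed in the same flask by Suzuki–Miyaura coupling with the ortho-bromophenol, both of which tolerate aldehyde and free phenol; borylating the vinyl partner avoids an electron-rich ortho-hydroxyarylboronic acid that would protodeboronate.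

Step 5
Reactants: 10 3-[4-(benzyloxy)-2-hydroxyphenyl]-5,7-dimethoxy-2H-chromene-8-carbaldehyde
Product: 11 (3R)-3-[4-(benzyloxy)-2-hydroxyphenyl]-5,7-dimethoxy-3,4-dihydro-2H-chromene-8-carbaldehyde
Conditions: [Ir(cod)(L)]B[C6H3-3,5-(CF3)2]4 (2 mol%; L = (S)-4-tert-butyl-2-[2-(diphenylphosphino)phenyl]-4,5-dihydrooxazole or its antipode, whichever gives 3R), H2 (50 bar), CH2Cl2, 25 °C
Reagents that add atoms: none
Why: Iridium-catalysed asymmetric hydrogenation of a trisubstituted cyclic styrene (3-aryl-2H-chromene) with a chiral P,N-ligand complex, in which the catalyst delivers H2 to one face of C3=C4 and so sets C3 as R, while the benzyl ether and the hindered aryl aldehyde should not be reduced.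

Step 6
Reactants: 11 (3R)-3-[4-(benzyloxy)-2-hydroxyphenyl]-5,7-dimethoxy-3,4-dihydro-2H-chromene-8-carbaldehyde
Product: 13 (3R)-3-[4-(benzyloxy)-3-formyl-2-hydroxyphenyl]-5,7-dimethoxy-3,4-dihydro-2H-chromene-8-carbaldehyde, via salicyl alcohol 12 (not isolated)
Conditions: MgCl2, Et3N, (CH2O)n, MeCN, reflux; then aq. HCl
Reagents that add atoms: formaldehyde (as paraformaldehyde), C=O
Why: Magnesium phenoxide-directed ortho-formylation (Casnati–Skattebøl), in which the aryloxymagnesium species delivers formaldehyde to C3', the only free ortho position of the 2'-phenol, and a second formaldehyde oxidizes the benzylic alkoxide; ring A has no free phenol and is untouched.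

Step 7
Reactants: 13 (3R)-3-[4-(benzyloxy)-3-formyl-2-hydroxyphenyl]-5,7-dimethoxy-3,4-dihydro-2H-chromene-8-carbaldehyde; 14 (2-methylprop-1-en-1-yl)boronic acid
Product: 17 (3R)-3-[5-(benzyloxy)-2,2-dimethyl-2H-chromen-8-yl]-5,7-dimethoxy-3,4-dihydro-2H-chromene-8-carbaldehyde, via allylic amine 15 (not isolated), via ortho-quinone methide 16 (not isolated)
Conditions: 14 (2 equiv), Bn2NH (40 mol%), 1,4-dioxane, 90 °C
Reagents that add atoms: none
Why: Dibenzylamine condenses with the ring-B formyl group to an iminium ion, 14 binds the adjacent 2'-phenoxide as a boronate ate complex, and the 2-methylprop-1-enyl group migrates intramolecularly from boron to the iminium carbon, which forms the C4''–C3'' bond (15). At 90 °C the allylic amine loses dibenzylamine, which re-enters the cycle, to give ortho-quinone methide 16, and this closes the pyran by a thermal oxa-6π-electrocyclization (a pericyclic closure of the 1-oxatriene O2'=C2'–C3'=C4''–C3''=C2'', not an ionic exo or endo attack), which forms the O1''–C2'' bond and restores the arene. The closest known reaction type is the amine-catalysed Petasis borono-Mannich condensation of salicylaldehydes with alkenylboronic acids that leads to 2H-chromenes. No stereocenter is created, since C2'' carries two methyl groups and C3'' and C4'' are sp2, and C3 of the chroman is not touched. The step needs chemoselectivity between the two formyl groups and regioselectivity between O2' and O4': the ring-A aldehyde has no free ortho-hydroxyl (7-OMe on one side, the ring oxygen on the other) and cannot form the ate complex, and O4' is benzylated, so only O2' can close the ring.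

Step 8
Reactants: 17 (3R)-3-[5-(benzyloxy)-2,2-dimethyl-2H-chromen-8-yl]-5,7-dimethoxy-3,4-dihydro-2H-chromene-8-carbaldehyde
Product: 19 (3R)-7-hydroxy-3-(5-hydroxy-2,2-dimethyl-2H-chromen-8-yl)-5-methoxy-3,4-dihydro-2H-chromene-8-carbaldehyde, via debenzylated phenol 18 (not isolated)
Conditions: BCl3 (5 equiv), C6HMe5 (3 equiv), CH2Cl2, −78 to 0 °C; then MeOH, aq. NaHCO3
Reagents that add atoms: none
Why: Boron trichloride ether cleavage, in which the benzyl ether falls at low temperature with pentamethylbenzene as cation scavenger and the 7-methoxy group is cleaved through its six-membered chelate with the 8-formyl group, whereas the 5-methoxy group para to the aldehyde cannot chelate and should stay.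

Compound list
1 | 2-hydroxy-4,6-dimethoxybenzaldehyde | COc1cc(O)c(C=O)c(OC)c1 | starting material
2 | 2,3-dibromoprop-1-ene | C=C(Br)CBr | starting material
3 | 2-[(2-bromoprop-2-en-1-yl)oxy]-4,6-dimethoxybenzaldehyde | COc1cc(OCC(Br)=C)c(C=O)c(OC)c1 | intermediate
4 | 5-(2-bromoprop-2-en-1-yl)-2,4-dimethoxy-6-oxocyclohexa-1,3-diene-1-carbaldehyde (racemic Claisen dienone) | O=CC1=C(OC)C=C(OC)C(CC(Br)=C)C1=O | intermediate
5 | 3-(2-bromoprop-2-en-1-yl)-2-hydroxy-4,6-dimethoxybenzaldehyde | COc1cc(OC)c(C=O)c(O)c1CC(Br)=C | intermediate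
6 | 5-(2-bromoprop-2-en-1-ylidene)-2,4-dimethoxy-6-oxocyclohexa-1,3-diene-1-carbaldehyde (ortho-quinone methide) | O=CC1=C(OC)C=C(OC)C(=CC(Br)=C)C1=O | intermediate
7 | 3-bromo-5,7-dimethoxy-2H-chromene-8-carbaldehyde | COc1cc(OC)c(C=O)c2c1C=C(Br)CO2 | intermediate
8 | 5-(benzyloxy)-2-bromophenol | Oc1cc(OCc2ccccc2)ccc1Br | starting material
9 | 5,7-dimethoxy-3-(4,4,5,5-tetramethyl-1,3,2-dioxaborolan-2-yl)-2H-chromene-8-carbaldehyde | COc1cc(OC)c(C=O)c2c1C=C(B1OC(C)(C)C(C)(C)O1)CO2 | intermediate
10 | 3-[4-(benzyloxy)-2-hydroxyphenyl]-5,7-dimethoxy-2H-chromene-8-carbaldehyde | COc1cc(OC)c(C=O)c2c1C=C(c1ccc(OCc3ccccc3)cc1O)CO2 | intermediate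
11 | (3R)-3-[4-(benzyloxy)-2-hydroxyphenyl]-5,7-dimethoxy-3,4-dihydro-2H-chromene-8-carbaldehyde | COc1cc(OC)c(C=O)c2c1C[C@H](c1ccc(OCc3ccccc3)cc1O)CO2 | intermediate
12 | (3R)-3-[4-(benzyloxy)-2-hydroxy-3-(hydroxymethyl)phenyl]-5,7-dimethoxy-3,4-dihydro-2H-chromene-8-carbaldehyde | COc1cc(OC)c(C=O)c2c1C[C@H](c1ccc(OCc3ccccc3)c(CO)c1O)CO2 | intermediate
13 | (3R)-3-[4-(benzyloxy)-3-formyl-2-hydroxyphenyl]-5,7-dimethoxy-3,4-dihydro-2H-chromene-8-carbaldehyde | COc1cc(OC)c(C=O)c2c1C[C@H](c1ccc(OCc3ccccc3)c(C=O)c1O)CO2 | intermediate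
14 | (2-methylprop-1-en-1-yl)boronic acid | CC(C)=CB(O)O | starting material
15 | (3R)-3-{4-(benzyloxy)-3-[1-(dibenzylamino)-3-methylbut-2-en-1-yl]-2-hydroxyphenyl}-5,7-dimethoxy-3,4-dihydro-2H-chromene-8-carbaldehyde (both epimers at the amine-bearing carbon) | COc1cc(OC)c(C=O)c2c1C[C@H](c1ccc(OCc3ccccc3)c(C(C=C(C)C)N(Cc3ccccc3)Cc3ccccc3)c1O)CO2 | intermediate
16 | (3R)-3-[4-(benzyloxy)-5-(3-methylbut-2-en-1-ylidene)-6-oxocyclohexa-1,3-dien-1-yl]-5,7-dimethoxy-3,4-dihydro-2H-chromene-8-carbaldehyde (ortho-quinone methide) | COc1cc(OC)c(C=O)c2c1C[C@H](C1=CC=C(OCc3ccccc3)C(=CC=C(C)C)C1=O)CO2 | intermediate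
17 | (3R)-3-[5-(benzyloxy)-2,2-dimethyl-2H-chromen-8-yl]-5,7-dimethoxy-3,4-dihydro-2H-chromene-8-carbaldehyde | COc1cc(OC)c(C=O)c2c1C[C@H](c1ccc(OCc3ccccc3)c3c1OC(C)(C)C=C3)CO2 | intermediate
18 | (3R)-3-(5-hydroxy-2,2-dimethyl-2H-chromen-8-yl)-5,7-dimethoxy-3,4-dihydro-2H-chromene-8-carbaldehyde | COc1cc(OC)c(C=O)c2c1C[C@H](c1ccc(O)c3c1OC(C)(C)C=C3)CO2 | intermediate
19 | (3R)-7-hydroxy-3-(5-hydroxy-2,2-dimethyl-2H-chromen-8-yl)-5-methoxy-3,4-dihydro-2H-chromene-8-carbaldehyde | COc1cc(O)c(C=O)c2c1C[C@H](c1ccc(O)c3c1OC(C)(C)C=C3)CO2 | target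

Total step count: 8. Longest linear sequence: 8 steps (1 to 19); 2, 8 and 14 are bought and enter directly.

Steps most likely to fail

Step 3. The first hydride abstraction may be slow on the bromoallyl compound and overlap with a second one at the O–CH2 group of the product, which would carry 7 on to a benzopyrylium ion. Fallback, from 1 back to 7: alkylation of 1 with propargyl bromide (K2CO3, DMF) would give 4,6-dimethoxy-2-(prop-2-yn-1-yloxy)benzaldehyde F1. Heating in N,N-diethylaniline at 200 °C (propargyl Claisen rearrangement, [1,5]-hydrogen shift, electrocyclization) would give 5,7-dimethoxy-2H-chromene-8-carbaldehyde F2. Bromine addition (Br2, CH2Cl2, −78 °C) would give (±)-trans-3,4-dibromo-5,7-dimethoxy-3,4-dihydro-2H-chromene-8-carbaldehyde F3, and DBU would then remove HBr with loss of the benzylic bromide to rejoin the route at 7.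

Step 5. Facial selectivity may be poor, or the catalyst may be slowed, because the free 2'-hydroxyl can bind iridium and the alkene is flanked by the 5-methoxy group and an ortho-substituted aryl group. Fallback, from 10 back to 11: hydrogenation with the achiral complex [Ir(cod)(PCy3)(C5H5N)]PF6 would give racemic 3-[4-(benzyloxy)-2-hydroxyphenyl]-5,7-dimethoxy-3,4-dihydro-2H-chromene-8-carbaldehyde F4. Preparative chromatography on a chiral stationary phase would then deliver the R enantiomer, which is 11.

Step 7. Iminium formation and alkenyl transfer at the doubly ortho-substituted aldehyde may be slower than protodeboronation of 14, or the sequence may stall at amine 15. Fallback, from 11 back to 17, with step 6 left out: condensation of 11 with 3-methylbut-2-enal, phenylboronic acid and catalytic acetic acid (toluene, reflux, water removal) would form at O2' and C3' the cyclic boronate (3R)-3-[5-(benzyloxy)-4-(2-methylprop-1-en-1-yl)-2-phenyl-4H-1,3,2-benzodioxaborinin-8-yl]-5,7-dimethoxy-3,4-dihydro-2H-chromene-8-carbaldehyde F5. This fragments on heating to the same ortho-quinone methide 16, which closes to 17. This fallback builds the pyran from the aryl–C4'' and O1''–C2'' bonds instead.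

Further compounds
F1 | step 3 | 4,6-dimethoxy-2-(prop-2-yn-1-yloxy)benzaldehyde | COc1cc(OCC#C)c(C=O)c(OC)c1
F2 | step 3 | 5,7-dimethoxy-2H-chromene-8-carbaldehyde | COc1cc(OC)c(C=O)c2c1C=CCO2
F3 | step 3 | (±)-trans-3,4-dibromo-5,7-dimethoxy-3,4-dihydro-2H-chromene-8-carbaldehyde (one enantiomer drawn) | COc1cc(OC)c(C=O)c2c1[C@@H](Br)[C@H](Br)CO2
F4 | step 5 | racemic 3-[4-(benzyloxy)-2-hydroxyphenyl]-5,7-dimethoxy-3,4-dihydro-2H-chromene-8-carbaldehyde | COc1cc(OC)c(C=O)c2c1CC(c1ccc(OCc3ccccc3)cc1O)CO2
F5 | step 7 | (3R)-3-[5-(benzyloxy)-4-(2-methylprop-1-en-1-yl)-2-phenyl-4H-1,3,2-benzodioxaborinin-8-yl]-5,7-dimethoxy-3,4-dihydro-2H-chromene-8-carbaldehyde (both epimers at C4 of the boron ring) | COc1cc(OC)c(C=O)c2c1C[C@H](c1ccc(OCc3ccccc3)c3c1OB(c1ccccc1)OC3C=C(C)C)CO2
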